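## Retrosynthetic overview

1. Target 30 is a cis-fused (5-epi) 4,9-friedodrimane: ring A (C1–C5, C10; C3=C4, 4-Me, 5-Me), ring B (C5–C10; 8-Me, 9-Me, 9-CH2Ar), with C11 bound to C7 of a 5-methoxy-2-methylbenzoxazol-6-ol. The last operations (O-desilylation, removal of a C2 oxygen, C4 methylation) lead back to the cis-fused enone 25.
2. Key disconnection C9–C10: ring A comes first, as the 4-methyl-4-alkylcyclohexa-2,5-dienone 24, and ring B is closed last by an iron-hydride (MHAT) 6-exo radical cyclization of a C9 radical onto C10. Enabling feature: C5 is a quaternary carbon of ring A standing between C10–H and C4, so ring A is a masked dienone with two identical arms (C10=C1 and C4=C3). A tether from C5 can reach C10 only cis (5-Me/10-H cis, as in 30), and the arm left over (C2=O, C3=C4) is where the 4-methyl and the C3=C4 alkene are made.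
3. C11–C7(arene): aromatic Claisen rearrangement (the 6-OH of 30 is ortho to the C11 methylene) of the ether from phenol 6 and allyl bromide 18.
4. C5–C6: Stork–Danheiser alkylation of 8 with iodide 14. C8, the only stereocenter brought into 24, comes from Ru–BINAP hydrogenation of α-methylene-γ-butyrolactone; the lactone carbon becomes C9 of a 2-substituted allylsilane.
5. Benzoxazole 6: from 3-(benzyloxy)-4-methoxybenzaldehyde by nitration, Dakin oxidation, hydrogenation and orthoacetate cyclization.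

Key step: step 14

Remark: the decalin is numbered as in drimanes (C11 = benzylic CH2). Compounds 15 to 23 are carried as mixtures of the two epimers at the future C5, which is no longer a stereocenter in 24.

## Route

Step 1
Reactants: 1 3-(benzyloxy)-4-methoxybenzaldehyde
Product: 2 5-(benzyloxy)-4-methoxy-2-nitrobenzaldehyde
Conditions: conc. HNO3, 0 to 15 °C
Reagents that add atoms: nitric acid, O[N+](=O)[O-]
Why: Electrophilic aromatic nitration should go to the ring position para to the benzyloxy group and ortho to the aldehyde, the standard outcome for O-alkylated isovanillins.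

Step 2
Reactants: 2 5-(benzyloxy)-4-methoxy-2-nitrobenzaldehyde
Product: 4 5-(benzyloxy)-4-methoxy-2-nitrophenol, via aryl formate 3 (not isolated)
Conditions: mCPBA, CH2Cl2, 40 °C; then K2CO3 (cat.), MeOH, rt
Reagents that add atoms: mCPBA, O=C(OO)c1cccc(Cl)c1
Why: Baeyer–Villiger (Dakin-type) oxidation in which the aryl group, activated by the para-methoxy group, migrates in preference to hydrogen, followed by methanolysis of the formate.

Step 3
Reactants: 4 5-(benzyloxy)-4-methoxy-2-nitrophenol
Product: 6 5-methoxy-2-methyl-1,3-benzoxazol-6-ol, via aminoresorcinol 5 (not isolated)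
Conditions: H2 (1 atm), Pd/C, EtOAc/EtOH, rt; filter under argon; then MeC(OEt)3, pyridinium p-toluenesulfonate (cat.), 90 °C
Reagents that add atoms: triethyl orthoacetate, CC(OCC)(OCC)OCC
Why: Hydrogenation reduces the nitro group and hydrogenolyses the benzyl ether, and the air-sensitive o-aminophenol is condensed at once with the orthoester (benzoxazole formation), only the hydroxyl ortho to nitrogen being able to close the ring.

Step 4
Reactants: 7 3-ethoxycyclohex-2-en-1-one
Product: 8 3-ethoxy-6-methylcyclohex-2-en-1-one (racemic)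
Conditions: LiN(iPr)2, THF, −78 °C; MeI, −78 °C to rt
Reagents that add atoms: iodomethane, CI
Why: Kinetic α′-enolate methylation of a vinylogous ester (Stork–Danheiser alkylation).

Step 5
Reactants: 9 3-methylideneoxolan-2-one (α-methylene-γ-butyrolactone)
Product: 10 (3S)-3-methyloxolan-2-one
Conditions: H2 (50 atm), Ru(OAc)2[(R)-BINAP] (0.5 mol%), CH2Cl2, 50 °C
Reagents that add atoms: none
Why: Ru–BINAP asymmetric hydrogenation of an α-methylene lactone (Noyori–Takaya type) sets C8; the (R)-ligand is expected to deliver the (S)-lactone, a known compound against which the sense is to be checked, the ligand antipode being used otherwise.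

Step 6
Reactants: 10 (3S)-3-methyloxolan-2-one
Product: 12 (3S)-3-methyl-4-[(trimethylsilyl)methyl]pent-4-en-1-ol, via bis(silylmethyl) carbinol 11 (not isolated)
Conditions: Me3SiCH2MgCl (3.5 equiv), CeCl3 (anhydrous), THF, −78 °C to rt; then silica gel, CH2Cl2, rt
Reagents that add atoms: (trimethylsilyl)methylmagnesium chloride, C[Si](C)(C)C[Mg]Cl
Why: Cerium-mediated double addition to the lactone followed by Peterson elimination (Bunnelle–Lee allylsilane synthesis), the weakly basic organocerium reagent being expected to leave the α-stereocenter untouched.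

Step 7
Reactants: 12 (3S)-3-methyl-4-[(trimethylsilyl)methyl]pent-4-en-1-ol
Product: 14 [(3S)-5-iodo-3-methyl-2-methylidenepentyl](trimethyl)silane, via mesylate 13 (not isolated)
Conditions: MsCl, Et3N, CH2Cl2, 0 °C; then NaI, acetone, 50 °C
Reagents that add atoms: sodium iodide, [Na+].[I-]
Why: Mesylation and Finkelstein displacement, chosen over I2/PPh3 because iodine would attack the allylsilane.

Step 8
Reactants: 8 3-ethoxy-6-methylcyclohex-2-en-1-one; 14 [(3S)-5-iodo-3-methyl-2-methylidenepentyl](trimethyl)silane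
Product: 15 3-ethoxy-6-methyl-6-{(3S)-3-methyl-4-[(trimethylsilyl)methyl]pent-4-en-1-yl}cyclohex-2-en-1-one (both C6 epimers)
Conditions: LiN(iPr)2 (1.0 equiv), THF, −78 °C; then 14, DMPU, −78 °C to rt
Reagents that add atoms: none
Why: Stork–Danheiser alkylation of the tertiary α′-enolate with a primary iodide builds the quaternary carbon C5, whose configuration does not matter because it becomes prochiral in 24.

Step 9
Reactants: 15 3-ethoxy-6-methyl-6-{(3S)-3-methyl-4-[(trimethylsilyl)methyl]pent-4-en-1-yl}cyclohex-2-en-1-one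
Product: 17 4-methyl-4-{(3S)-3-methyl-4-[(trimethylsilyl)methyl]pent-4-en-1-yl}cyclohex-2-en-1-one (both C4 epimers), via allylic alcohol 16 (not isolated)
Conditions: iBu2AlH, toluene, −78 °C; then 1 M aq. oxalic acid, THF, 0 °C
Reagents that add atoms: water, O
Why: 1,2-Reduction and mild acid hydrolysis of the enol ether with loss of the original oxygen (Stork–Danheiser enone transposition), short exposure to weak acid sparing the allylsilane.

Step 10
Reactants: 17 4-methyl-4-{(3S)-3-methyl-4-[(trimethylsilyl)methyl]pent-4-en-1-yl}cyclohex-2-en-1-one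
Product: 18 4-[(3S)-4-(bromomethyl)-3-methylpent-4-en-1-yl]-4-methylcyclohex-2-en-1-one (both C4 epimers)
Conditions: NBS, propylene oxide, CH2Cl2, −78 °C
Reagents that add atoms: N-bromosuccinimide, O=C1CCC(=O)N1Br
Why: SE2′ bromodesilylation of the allylsilane, by far the most electron-rich alkene present; the allyl shift is degenerate and gives the 2-substituted allyl bromide.

Step 11
Reactants: 18 4-[(3S)-4-(bromomethyl)-3-methylpent-4-en-1-yl]-4-methylcyclohex-2-en-1-one; 6 5-methoxy-2-methyl-1,3-benzoxazol-6-ol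
Product: 19 4-[(3S)-4-{[(5-methoxy-2-methyl-1,3-benzoxazol-6-yl)oxy]methyl}-3-methylpent-4-en-1-yl]-4-methylcyclohex-2-en-1-one (both C4 epimers)
Conditions: K2CO3, DMF, rt
Reagents that add atoms: none
Why: Williamson O-allylation of the phenol with a reactive allylic bromide under conditions that leave the enone alone.

Step 12
Reactants: 19 4-[(3S)-4-{[(5-methoxy-2-methyl-1,3-benzoxazol-6-yl)oxy]methyl}-3-methylpent-4-en-1-yl]-4-methylcyclohex-2-en-1-one
Product: 22 4-[(3S)-4-{[6-(tert-butyldimethylsilyloxy)-5-methoxy-2-methyl-1,3-benzoxazol-7-yl]methyl}-3-methylpent-4-en-1-yl]-4-methylcyclohex-2-en-1-one (both C4 epimers), via aryl trimethylsilyl ether 20 (not isolated), via free phenol 21 (not isolated)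
Conditions: N,O-bis(trimethylsilyl)acetamide, N,N-diethylaniline, 190 °C (sealed tube); then K2CO3 (cat.), MeOH, rt; then TBSCl, imidazole, DMF, 40 °C
Reagents that add atoms: tert-butyldimethylsilyl chloride, CC(C)(C)[Si](C)(C)Cl
Why: Aromatic Claisen rearrangement to C7, the only free ortho position (the other one carries OMe), with in situ O-silylation to keep the new phenol from attacking the alkene, followed by exchange of the labile TMS group for TBS.

Step 13
Reactants: 22 4-[(3S)-4-{[6-(tert-butyldimethylsilyloxy)-5-methoxy-2-methyl-1,3-benzoxazol-7-yl]methyl}-3-methylpent-4-en-1-yl]-4-methylcyclohex-2-en-1-one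
Product: 24 4-[(3S)-4-{[6-(tert-butyldimethylsilyloxy)-5-methoxy-2-methyl-1,3-benzoxazol-7-yl]methyl}-3-methylpent-4-en-1-yl]-4-methylcyclohexa-2,5-dien-1-one, via α-phenylselanyl ketone 23 (not isolated)
Conditions: LiN(SiMe3)2 (1.05 equiv), THF, −78 °C; PhSeBr; then H2O2, pyridine, CH2Cl2, 0 °C
Reagents that add atoms: none
Why: α′-Selenenylation and selenoxide syn-elimination give the cross-conjugated dienone, in which the two enone arms are identical so that both epimers converge to one compound.

Step 14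
Reactants: 24 4-[(3S)-4-{[6-(tert-butyldimethylsilyloxy)-5-methoxy-2-methyl-1,3-benzoxazol-7-yl]methyl}-3-methylpent-4-en-1-yl]-4-methylcyclohexa-2,5-dien-1-one
Product: 25 (4aS,7S,8R,8aS)-8-{[6-(tert-butyldimethylsilyloxy)-5-methoxy-2-methyl-1,3-benzoxazol-7-yl]methyl}-4a,7,8-trimethyl-4a,5,6,7,8,8a-hexahydronaphthalen-2(1H)-one (cis-fused)
Conditions: Fe(acac)3 (0.5 equiv), PhSiH3 (2.5 equiv), EtOH/ethylene glycol 5:1 (0.01 M), 60 °C, argon
Reagents that add atoms: none
Why: An iron hydride formed from Fe(acac)3 and PhSiH3 transfers a hydrogen atom to the terminal CH2 of the electron-rich 1,1-disubstituted alkene (Markovnikov), the tertiary C9 radical adds to C10, the β-carbon of one enone arm, and the α-keto radical is reduced by divalent iron and protonated by ethanol. The closest known reaction type is the iron-hydride (MHAT) reductive olefin–enone coupling of Baran in its intramolecular form, including radical desymmetrization of 4,4-disubstituted cyclohexadienones. Ring B is the only ring closed, in a 6-exo-trig radical mode. At C5 and C10 the fusion must be cis because the tether reaches C10 only from the face of the planar dienone on which C6 sits, and which of the two diastereotopic arms reacts is decided by C8, whose methyl group sits equatorial with H8 near the radical plane in the chair-like transition state; at C9 the bulky arylmethyl group should take the exo (equatorial) site and the methyl group created by hydrogen transfer the site over ring A. The step needs hydrogen-atom transfer to the alkyl-substituted alkene and not to the electron-poor dienone (secured by the polarity of the iron hydride), attack at C10 and not at C1 (polarity-matched β-addition of a nucleophilic radical), and no quenching of the C9 radical by a phenolic O–H (secured by the TBS ether).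

Step 15
Reactants: 25 (4aS,7S,8R,8aS)-8-{[6-(tert-butyldimethylsilyloxy)-5-methoxy-2-methyl-1,3-benzoxazol-7-yl]methyl}-4a,7,8-trimethyl-4a,5,6,7,8,8a-hexahydronaphthalen-2(1H)-one
Product: 27 (4aR,7S,8R,8aS)-8-{[6-(tert-butyldimethylsilyloxy)-5-methoxy-2-methyl-1,3-benzoxazol-7-yl]methyl}-4,4a,7,8-tetramethyl-4a,5,6,7,8,8a-hexahydronaphthalen-2(1H)-one, via trimethylsilyl enol ether 26 (not isolated)
Conditions: Me2CuLi, Me3SiCl, THF, −78 °C; then Pd(OAc)2 (1.1 equiv), MeCN, rt
Reagents that add atoms: lithium dimethylcuprate, [Li+].C[Cu-]C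
Why: Silyl-chloride-accelerated conjugate methylation at C4 and Saegusa–Ito dehydrogenation of the regiodefined silyl enol ether restore the C3=C4 enone, now carrying the C4 methyl group.

Step 16
Reactants: 27 (4aR,7S,8R,8aS)-8-{[6-(tert-butyldimethylsilyloxy)-5-methoxy-2-methyl-1,3-benzoxazol-7-yl]methyl}-4,4a,7,8-tetramethyl-4a,5,6,7,8,8a-hexahydronaphthalen-2(1H)-one
Product: 28 (4aR,7S,8R,8aS)-8-{[6-(tert-butyldimethylsilyloxy)-5-methoxy-2-methyl-1,3-benzoxazol-7-yl]methyl}-4,4a,7,8-tetramethyl-1,2,4a,5,6,7,8,8a-octahydronaphthalen-2-ol (both C2 epimers)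
Conditions: NaBH4, CeCl3·7H2O, MeOH, −20 °C
Reagents that add atoms: none
Why: Luche 1,2-reduction of the enone, the configuration of the new carbinol being irrelevant.

Step 17
Reactants: 28 (4aR,7S,8R,8aS)-8-{[6-(tert-butyldimethylsilyloxy)-5-methoxy-2-methyl-1,3-benzoxazol-7-yl]methyl}-4,4a,7,8-tetramethyl-1,2,4a,5,6,7,8,8a-octahydronaphthalen-2-ol
Product: 29 6-(tert-butyldimethylsilyloxy)-5-methoxy-2-methyl-7-{[(1R,2S,4aR,8aS)-1,2,4a,5-tetramethyl-1,2,3,4,4a,7,8,8a-octahydronaphthalen-1-yl]methyl}-1,3-benzoxazole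
Conditions: Et3SiH (5 equiv), BF3·OEt2 (2.5 equiv), CH2Cl2, −78 to −30 °C
Reagents that add atoms: none
Why: Ionic hydrogenation of the allylic alcohol, in which hydride should enter the allyl cation at the secondary terminus C2 and not at the neopentyl tertiary terminus C4, leaving the trisubstituted C3=C4 alkene.

Step 18
Reactants: 29 6-(tert-butyldimethylsilyloxy)-5-methoxy-2-methyl-7-{[(1R,2S,4aR,8aS)-1,2,4a,5-tetramethyl-1,2,3,4,4a,7,8,8a-octahydronaphthalen-1-yl]methyl}-1,3-benzoxazole
Product: 30 5-methoxy-2-methyl-7-{[(1R,2S,4aR,8aS)-1,2,4a,5-tetramethyl-1,2,3,4,4a,7,8,8a-octahydronaphthalen-1-yl]methyl}-1,3-benzoxazol-6-ol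
Conditions: Bu4NF, THF, 0 °C; aq. NH4Cl
Reagents that add atoms: none
Why: Fluoride cleavage of the aryl silyl ether under conditions that touch neither the alkene nor the benzoxazole.

## Compound list

1 | 3-(benzyloxy)-4-methoxybenzaldehyde | COc1ccc(C=O)cc1OCc1ccccc1 | starting material
2 | 5-(benzyloxy)-4-methoxy-2-nitrobenzaldehyde | COc1cc([N+](=O)[O-])c(C=O)cc1OCc1ccccc1 | intermediate
3 | 5-(benzyloxy)-4-methoxy-2-nitrophenyl formate | COc1cc([N+](=O)[O-])c(OC=O)cc1OCc1ccccc1 | intermediate (not isolated)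
4 | 5-(benzyloxy)-4-methoxy-2-nitrophenol | COc1cc([N+](=O)[O-])c(O)cc1OCc1ccccc1 | intermediate
5 | 4-amino-6-methoxybenzene-1,3-diol | COc1cc(N)c(O)cc1O | intermediate (not isolated)
6 | 5-methoxy-2-methyl-1,3-benzoxazol-6-ol | COc1cc2nc(C)oc2cc1O | intermediate
7 | 3-ethoxycyclohex-2-en-1-one | CCOC1=CC(=O)CCC1 | starting material
8 | 3-ethoxy-6-methylcyclohex-2-en-1-one (racemic) | CCOC1=CC(=O)C(C)CC1 | intermediate
9 | 3-methylideneoxolan-2-one | C=C1CCOC1=O | starting material
10 | (3S)-3-methyloxolan-2-one | C[C@H]1CCOC1=O | intermediate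
11 | (3S)-3-methyl-5-(trimethylsilyl)-4-[(trimethylsilyl)methyl]pentane-1,4-diol | C[C@@H](CCO)C(O)(C[Si](C)(C)C)C[Si](C)(C)C | intermediate (not isolated)
12 | (3S)-3-methyl-4-[(trimethylsilyl)methyl]pent-4-en-1-ol | C[C@@H](CCO)C(=C)C[Si](C)(C)C | intermediate
13 | (3S)-3-methyl-4-[(trimethylsilyl)methyl]pent-4-en-1-yl methanesulfonate | C[C@@H](CCOS(C)(=O)=O)C(=C)C[Si](C)(C)C | intermediate (not isolated)
14 | [(3S)-5-iodo-3-methyl-2-methylidenepentyl](trimethyl)silane | C[C@@H](CCI)C(=C)C[Si](C)(C)C | intermediate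
15 | 3-ethoxy-6-methyl-6-{(3S)-3-methyl-4-[(trimethylsilyl)methyl]pent-4-en-1-yl}cyclohex-2-en-1-one (both C6 epimers) | CCOC1=CC(=O)C(C)(CC[C@H](C)C(=C)C[Si](C)(C)C)CC1 | intermediate
16 | 3-ethoxy-6-methyl-6-{(3S)-3-methyl-4-[(trimethylsilyl)methyl]pent-4-en-1-yl}cyclohex-2-en-1-ol | CCOC1=CC(O)C(C)(CC[C@H](C)C(=C)C[Si](C)(C)C)CC1 | intermediate (not isolated)
17 | 4-methyl-4-{(3S)-3-methyl-4-[(trimethylsilyl)methyl]pent-4-en-1-yl}cyclohex-2-en-1-one (both C4 epimers) | O=C1C=CC(C)(CC[C@H](C)C(=C)C[Si](C)(C)C)CC1 | intermediate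
18 | 4-[(3S)-4-(bromomethyl)-3-methylpent-4-en-1-yl]-4-methylcyclohex-2-en-1-one (both C4 epimers) | O=C1C=CC(C)(CC[C@H](C)C(=C)CBr)CC1 | intermediate
19 | 4-[(3S)-4-{[(5-methoxy-2-methyl-1,3-benzoxazol-6-yl)oxy]methyl}-3-methylpent-4-en-1-yl]-4-methylcyclohex-2-en-1-one (both C4 epimers) | O=C1C=CC(C)(CC[C@H](C)C(=C)COc2cc3oc(C)nc3cc2OC)CC1 | intermediate
20 | 4-methyl-4-[(3S)-3-methyl-4-{[5-methoxy-2-methyl-6-(trimethylsilyloxy)-1,3-benzoxazol-7-yl]methyl}pent-4-en-1-yl]cyclohex-2-en-1-one | O=C1C=CC(C)(CC[C@H](C)C(=C)Cc2c(O[Si](C)(C)C)c(OC)cc3nc(C)oc23)CC1 | intermediate (not isolated)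
21 | 4-[(3S)-4-[(6-hydroxy-5-methoxy-2-methyl-1,3-benzoxazol-7-yl)methyl]-3-methylpent-4-en-1-yl]-4-methylcyclohex-2-en-1-one | O=C1C=CC(C)(CC[C@H](C)C(=C)Cc2c(O)c(OC)cc3nc(C)oc23)CC1 | intermediate (not isolated)
22 | 4-[(3S)-4-{[6-(tert-butyldimethylsilyloxy)-5-methoxy-2-methyl-1,3-benzoxazol-7-yl]methyl}-3-methylpent-4-en-1-yl]-4-methylcyclohex-2-en-1-one (both C4 epimers) | O=C1C=CC(C)(CC[C@H](C)C(=C)Cc2c(O[Si](C)(C)C(C)(C)C)c(OC)cc3nc(C)oc23)CC1 | intermediate
23 | 6-(phenylselanyl) derivative of 22 | O=C1C=CC(C)(CC[C@H](C)C(=C)Cc2c(O[Si](C)(C)C(C)(C)C)c(OC)cc3nc(C)oc23)CC1[Se]c1ccccc1 | intermediate (not isolated)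
24 | 4-[(3S)-4-{[6-(tert-butyldimethylsilyloxy)-5-methoxy-2-methyl-1,3-benzoxazol-7-yl]methyl}-3-methylpent-4-en-1-yl]-4-methylcyclohexa-2,5-dien-1-one | O=C1C=CC(C)(CC[C@H](C)C(=C)Cc2c(O[Si](C)(C)C(C)(C)C)c(OC)cc3nc(C)oc23)C=C1 | intermediate
25 | (4aS,7S,8R,8aS)-8-{[6-(tert-butyldimethylsilyloxy)-5-methoxy-2-methyl-1,3-benzoxazol-7-yl]methyl}-4a,7,8-trimethyl-4a,5,6,7,8,8a-hexahydronaphthalen-2(1H)-one (cis-fused; 5-Me, 10-H and 9-CH2Ar on one face, 8-Me and 9-Me on the other) | COc1cc2nc(C)oc2c(C[C@]2(C)[C@@H](C)CC[C@@]3(C)C=CC(=O)C[C@@H]23)c1O[Si](C)(C)C(C)(C)C | intermediate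
26 | 4-methyl-2-(trimethylsilyloxy) silyl enol ether from 25 (C4 epimers) | COc1cc2nc(C)oc2c(C[C@]2(C)[C@@H](C)CC[C@@]3(C)C(C)C=C(O[Si](C)(C)C)C[C@@H]23)c1O[Si](C)(C)C(C)(C)C | intermediate (not isolated)
27 | (4aR,7S,8R,8aS)-8-{[6-(tert-butyldimethylsilyloxy)-5-methoxy-2-methyl-1,3-benzoxazol-7-yl]methyl}-4,4a,7,8-tetramethyl-4a,5,6,7,8,8a-hexahydronaphthalen-2(1H)-one | COc1cc2nc(C)oc2c(C[C@]2(C)[C@@H](C)CC[C@@]3(C)C(C)=CC(=O)C[C@@H]23)c1O[Si](C)(C)C(C)(C)C | intermediate
28 | (4aR,7S,8R,8aS)-8-{[6-(tert-butyldimethylsilyloxy)-5-methoxy-2-methyl-1,3-benzoxazol-7-yl]methyl}-4,4a,7,8-tetramethyl-1,2,4a,5,6,7,8,8a-octahydronaphthalen-2-ol (both C2 epimers) | COc1cc2nc(C)oc2c(C[C@]2(C)[C@@H](C)CC[C@@]3(C)C(C)=CC(O)C[C@@H]23)c1O[Si](C)(C)C(C)(C)C | intermediate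
29 | 6-(tert-butyldimethylsilyloxy)-5-methoxy-2-methyl-7-{[(1R,2S,4aR,8aS)-1,2,4a,5-tetramethyl-1,2,3,4,4a,7,8,8a-octahydronaphthalen-1-yl]methyl}-1,3-benzoxazole | COc1cc2nc(C)oc2c(C[C@]2(C)[C@@H](C)CC[C@@]3(C)C(C)=CCC[C@@H]23)c1O[Si](C)(C)C(C)(C)C | intermediate
30 | 5-methoxy-2-methyl-7-{[(1R,2S,4aR,8aS)-1,2,4a,5-tetramethyl-1,2,3,4,4a,7,8,8a-octahydronaphthalen-1-yl]methyl}-1,3-benzoxazol-6-ol | COc1cc2nc(C)oc2c(C[C@]2(C)[C@@H](C)CC[C@@]3(C)C(C)=CCC[C@@H]23)c1O | target

## Step count and risks

Total step count: 18. Longest linear sequence: 14 steps (steps 5 to 18, from 9).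

Steps most likely to fail:

1. Step 14. The C9 radical may be lost before ring closure (hydrogenation of the alkene, or chain-walking of the double bond toward C8 or into conjugation with the arene). At 60 °C the discrimination between the two enone arms, or between the two faces of the C9 radical, may also be poor. Fallback from 24 back to 25: dry HBr in CH2Cl2 at −78 °C is added in the Markovnikov sense to the 1,1-disubstituted alkene to give the tertiary bromide F1. This is cyclized in a halogen-abstraction chain with (Me3Si)3SiH and Et3B/air in toluene at −78 °C. The same 6-exo closure then runs without any metal hydride and at a temperature where the chair-like transition states are better separated.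

2. Step 12. If O-silylation is slower than hydrogen transfer from the new phenol to the alkene, the double bond may migrate into the C8=C9 position (abnormal Claisen pathway, which erases C8), or the phenol may add to the alkene to close a dihydrobenzofuran. Fallback from 6 and 18 back to 22, without any sigmatropic step: phenol 6 is brominated ortho to the hydroxyl group with NBS in MeCN to give the bromophenol F2. Silylation (TBSCl, imidazole) gives the silyl ether F3, and Miyaura borylation (B2pin2, Pd(dppf)Cl2, KOAc, dioxane, 90 °C) gives the pinacol boronate F4. Suzuki–Miyaura allyl–aryl coupling of F4 with allyl bromide 18 (Pd(PPh3)4, K2CO3, THF/H2O, 60 °C) should give 22 directly.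

3. Step 17. The allyl cation may take up hydride at the tertiary terminus C4 (giving the C2=C3 isomer) or lose a proton to give a diene. Fallback from 28 back to 29: the alcohol is acetylated (Ac2O, pyridine, DMAP) to the allylic acetate F5. This is reduced through a π-allylpalladium complex with Pd(PPh3)4 (5 mol%) and LiBHEt3 in THF at rt, where external hydride attacks the less hindered terminus C2.

Further compounds
F1 | step 14 | 4-{(3S)-4-bromo-5-[6-(tert-butyldimethylsilyloxy)-5-methoxy-2-methyl-1,3-benzoxazol-7-yl]-3,4-dimethylpentyl}-4-methylcyclohexa-2,5-dien-1-one (both epimers at the bromine-bearing carbon) | O=C1C=CC(C)(CC[C@H](C)C(C)(Br)Cc2c(O[Si](C)(C)C(C)(C)C)c(OC)cc3nc(C)oc23)C=C1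
F2 | step 12 | 7-bromo-5-methoxy-2-methyl-1,3-benzoxazol-6-ol | COc1cc2nc(C)oc2c(Br)c1O
F3 | step 12 | 7-bromo-6-(tert-butyldimethylsilyloxy)-5-methoxy-2-methyl-1,3-benzoxazole | COc1cc2nc(C)oc2c(Br)c1O[Si](C)(C)C(C)(C)C
F4 | step 12 | 6-(tert-butyldimethylsilyloxy)-5-methoxy-2-methyl-7-(4,4,5,5-tetramethyl-1,3,2-dioxaborolan-2-yl)-1,3-benzoxazole | COc1cc2nc(C)oc2c(B3OC(C)(C)C(C)(C)O3)c1O[Si](C)(C)C(C)(C)C
F5 | step 17 | (4aR,7S,8R,8aS)-8-{[6-(tert-butyldimethylsilyloxy)-5-methoxy-2-methyl-1,3-benzoxazol-7-yl]methyl}-4,4a,7,8-tetramethyl-1,2,4a,5,6,7,8,8a-octahydronaphthalen-2-yl acetate (both C2 epimers) | COc1cc2nc(C)oc2c(C[C@]2(C)[C@@H](C)CC[C@@]3(C)C(C)=CC(OC(C)=O)C[C@@H]23)c1O[Si](C)(C)C(C)(C)C
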